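## The problem

Target 28 is (2S,3S)-2-(3,4-dihydroxyphenyl)-3-(3,5-dihydroxyphenyl)-6-[(E)-2-(4-hydroxy-3-methoxyphenyl)ethenyl]-2,3-dihydro-1-benzofuran-4-ol, the 2,3-trans isomer. Its benzo ring (ring A) is a 1,2,3,5-tetrasubstituted benzene in which C3a, the carbon that carries C3, lies between two oxygenated carbons (C4–OH and C7a–O1). Attaching a bulky 1,2-diarylethyl group between the two oxygens of a ready-made resorcinol is the difficult connection. C3 is a triaryl methine that cannot be corrected later, whereas C2 is a benzylic ether carbon that C3 can control, either through inversion of a carbinol or through closure of a C2 cation anti to the C3 aryl group. The synthesis must therefore fix C3 absolutely and deliver C2 only relative to it. Six phenolic oxygens are present and exactly one is methylated, so every protecting group has to leave without touching an aryl methyl ether; the (E)-stilbene excludes hydrogenolysis, the O1–C2 bond (benzylic to a para-oxygenated ring) is acid-labile, and the free catechol is air-sensitive. The enabling feature is the substitution pattern of ring A (oxygen at C4, chain on C3a, oxygen at C7a, styryl at C6 para to C3a). This is the pattern formed when a 3-substituted cyclobutenone, through its vinylketene, combines with a siloxyalkyne, and the two oxygens are interchangeable by rotation about C3–C3a until O1–C2 is closed.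

## Retrosynthesis

**28 ⇐ 27.** Five O–benzyl bonds are cut last. Benzyl is preferred to methyl (indistinguishable from the guaiacyl methyl), to silyl (would not survive the organolithium steps or the fluoride step that precedes ring closure) and to acetals (acid). Removal must avoid hydrogen because of the stilbene, so BCl3 with pentamethylbenzene at −78 °C is asked to dealkylate while leaving the methyl ether and O1–C2 intact. The styryl group at C6 is out of reach of a C2 cation, so acid-triggered cyclisation onto the alkene has no geometric path.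

**27 ⇐ 26.** O1–C2 is cut. This is preferred to cutting C2–C3 or C3–C3a on the heterocycle, because it leaves an open-chain 1,2-diaryl-2-hydroxyethyl unit whose two stereocentres can be made by acyclic control. Triol 26 has the (1S,2R) side chain, so an intramolecular Mitsunobu etherification with inversion gives (2S). Either phenol of 26 may close, since both give the same product.

**26 ⇐ 25.** Two O–Si bonds are cut. Keeping the benzylic oxygen as a silyl ether and one ring-A oxygen as the silyl ether that the annulation delivers means one fluoride treatment exposes everything needed for ring closure.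

**25 ⇐ 14 + 20.** Ring A is taken apart at C3a–C4, C4–C5 and C7–C7a. The neighbouring option, alkylating a 5-styrylresorcinol at the position between its oxygens, fights both sterics and the innate preference for the flanking positions. The benzannulation instead places the chain between the oxygens by ketene–ynol ether polarity. The precursors are far simpler: acyclic siloxyalkyne 14, which already holds both stereocentres, and four-carbon cyclobutenone 20. The forward step must be regiospecific and must not disturb the side-chain stereocentres or the (E)-alkene.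

**14 ⇐ 13 ⇐ 12 ⇐ 11.** The O–C(sp) bond is cut: ynolate 13 is silylated on oxygen, and 13 arises by oxygen transfer to lithium acetylide 12. Acetylide 12 is what the second stage of a Corey–Fuchs sequence delivers from dibromoalkene 11, so it is oxidised in the flask in which it forms. The terminal alkyne is thus never protonated, isolated and deprotonated again, which saves a step and a second exposure of the propargylic benzylic hydrogen to base. A carbenoid homologation at the carboxyl oxidation level would instead expose an α-aryl, β-silyloxy carbonyl unit to LiCHBr2 and lithium amides, where enolisation means epimerisation at the future C3 or loss of silanolate.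

**11 ⇐ 10 ⇐ 9 ⇐ 8.** The dibromomethylidene carbon is removed, leaving aldehyde 10. The base-free dibromo-olefination is preferred to diazophosphonate/carbonate conditions because 10 is an α-aryl aldehyde. Aldehyde 10 comes from alcohol 9, and 9 from imide 8 by hydride cleavage of the auxiliary, which avoids alkoxide (retro-aldol, epimerisation).

**8 ⇐ 7 ⇐ 4 + 5; 4 ⇐ 1 + 2.** The bond between the future C2 and C3 is cut as an Evans syn aldol between arylacetyl imide 4 and aldehyde 5; it sets both stereocentres in one step from two achiral aromatic building blocks. The (R)-auxiliary 2 is required: it gives (2R,3R)-7, which maps onto (3S) of the target and onto the (R)-carbinol that inversion turns into (2S).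

**20 ⇐ 16 + 17; 16 ⇐ 15.** The bond between the cyclobutenone C3 and the styryl carbon is cut. An (E)-styryllithium from iodide 16 adds to vinylogous ester 17 and acid unveils the enone. Iodide 16 comes from aldehyde 15 by Takai olefination, which fixes the (E)-geometry that is then carried unchanged to 28.

## Roads not taken

**Alternative 1:** The cut is O1–C2 together with the C3–H bond, leading from dihydrobenzofuran A1 back to the achiral triarylethylene A2. In the forward step a confined chiral imidodiphosphorimidate acid would protonate the alkene of A2 at C3, and one of the two equivalent phenols would trap the C2 cation.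
- Merits: both stereocentres arise in one catalytic step from a flat, easily assembled precursor; no auxiliary is used; the route is clearly shorter than the 13 steps proposed here.
- Weak points: the absolute configuration rests on face-selective protonation of a triaryl alkene that gives a long-lived para-methoxybenzylic cation, and the precedent for this catalyst class lies with aliphatic alcohols and simple alkenes. Any uncatalysed acid pathway gives racemate, and C3, once wrong, cannot be repaired.
- Protecting groups: A1 carries four methyl ethers that must go while the guaiacyl methyl stays. Demethylation would therefore have to precede attachment of the styryl arm, so the Heck coupling would run on pentaphenol A3.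
- Comparison: this road is better in step count and atom economy. The chosen plan sets against it a C3 centre fixed by an auxiliary-controlled aldol of predictable sense and a protecting-group scheme that never has to distinguish methyl from methyl.

**Alternative 2:** C2–C3 and O1–C2 are cut in dihydrobenzofuran A4. Sulfone A5 would release ortho-quinone methide A6 under Cs2CO3; thiolanium salt A7 (as the enantiomer that gives (2S,3S)-A4), deprotonated at its benzylic carbon, would add to A6 and the betaine would close with loss of the sulfide.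
- Merits: it is the most convergent of the four ideas; the trans relationship is inherent in the anti betaine and its SN2 closure; the reaction type is known.
- Weak points: enantiocontrol with semi-stabilised benzylic ylides from stoichiometric chiral sulfides is generally less dependable than auxiliary control, and reversible betaine formation can erode it. A5 requires a diarylmethyl sulfone to be installed between two oxygens of a 5-bromoresorcinol monoether, the same positional problem the benzannulation avoids. The styryl arm still needs a late Heck coupling, and six benzyl groups must then be removed.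
- Comparison: this road is shorter and more convergent. The chosen plan offers a predictable absolute configuration and an unambiguous substitution pattern on ring A, at the price of a longer linear sequence.

**Alternative 3:** The 3,5-dihydroxyphenyl ring on C3 is cut, leading from resorcinol A8 back to triketone A9. Aqueous base would fold the chain by aldol attack of the terminal methyl carbon on the ketone attached to C3, followed by dehydration and enolisation.
- Merits: the aromatisation is biomimetic and reliable, and the ring arrives with free hydroxyls.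
- Weak points: in A9, C3 is α to a ketone and β to O1, so the base that triggers the fold can enolise C3 and expel the phenoxide by E1cB, erasing both stereocentres in the key step. The idea also does not say how the stereodefined dihydrobenzofuran is obtained, and the catechol methyl ethers again force demethylation before the styryl arm can be attached.
- Comparison: this road needs fewer protecting groups on the resorcinol ring. The chosen plan builds ring A instead, under neutral thermal conditions, with both stereocentres already in place and remote from the reacting π-system.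

Key step: step 10

Remark: in alternative 2 the sulfonyl group and the chiral sulfide are not fixed by the idea; p-tolylsulfonyl and trans-2,5-dimethylthiolane are drawn as representatives.

## Route

Step 1
Reactants: 1 3,5-bis(benzyloxy)phenylacetic acid; 2 (R)-4-benzyl-1,3-oxazolidin-2-one
Product: 4 (R)-4-benzyl-3-{[3,5-bis(benzyloxy)phenyl]acetyl}-1,3-oxazolidin-2-one, via mixed pivalic anhydride 3 (not isolated)
Conditions: PivCl, Et3N, THF, −20 °C; then 2, LiCl, −20 → 23 °C
Reagents that add atoms: none
Why: N-acylation of the oxazolidinone through the mixed anhydride with LiCl/Et3N activation is the standard way to arylacetyl imides; no stereocentre is at risk.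

Step 2
Reactants: 4 (R)-4-benzyl-3-{[3,5-bis(benzyloxy)phenyl]acetyl}-1,3-oxazolidin-2-one; 5 3,4-bis(benzyloxy)benzaldehyde
Product: 7 (4R)-4-benzyl-3-[(2R,3R)-3-[3,4-bis(benzyloxy)phenyl]-2-[3,5-bis(benzyloxy)phenyl]-3-hydroxypropanoyl]-1,3-oxazolidin-2-one, via dibutylboron Z-enolate 6 (not isolated)
Conditions: Bu2BOTf, iPr2NEt, CH2Cl2, −78 → 0 °C; 5, −78 → 0 °C; then pH 7 buffer, MeOH, H2O2, 0 °C
Reagents that add atoms: none
Why: Evans syn aldol: the Z-boron enolate reacts through a closed Zimmerman–Traxler chair with the auxiliary carbonyl turned away, so the aldehyde approaches the enolate face opposite the benzyl group of the (R)-auxiliary. This should set the α-carbon (future C3) and the carbinol (future C2) as (2R,3R), syn; the tight boron aldolate suppresses retro-aldol of the acidic arylacetyl system.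

Step 3
Reactants: 7 (4R)-4-benzyl-3-[(2R,3R)-3-[3,4-bis(benzyloxy)phenyl]-2-[3,5-bis(benzyloxy)phenyl]-3-hydroxypropanoyl]-1,3-oxazolidin-2-one
Product: 8 (4R)-4-benzyl-3-[(2R,3R)-3-[3,4-bis(benzyloxy)phenyl]-2-[3,5-bis(benzyloxy)phenyl]-3-(tert-butyldimethylsilyloxy)propanoyl]-1,3-oxazolidin-2-one
Conditions: TBSOTf, 2,6-lutidine, CH2Cl2, −78 → 0 °C
Reagents that add atoms: tert-butyldimethylsilyl triflate, CC(C)(C)[Si](C)(C)OS(=O)(=O)C(F)(F)F
Why: Silyl triflate with a hindered pyridine base silylates hindered secondary alcohols without generating an alkoxide, so neither retro-aldol nor α-epimerisation is expected.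

Step 4
Reactants: 8 (4R)-4-benzyl-3-[(2R,3R)-3-[3,4-bis(benzyloxy)phenyl]-2-[3,5-bis(benzyloxy)phenyl]-3-(tert-butyldimethylsilyloxy)propanoyl]-1,3-oxazolidin-2-one
Product: 9 (2S,3R)-3-[3,4-bis(benzyloxy)phenyl]-2-[3,5-bis(benzyloxy)phenyl]-3-(tert-butyldimethylsilyloxy)propan-1-ol
Conditions: LiBH4, H2O (1 equiv), Et2O/THF, 0 °C
Reagents that add atoms: none
Why: Reductive cleavage of the N-acyloxazolidinone with LiBH4 attacks the exocyclic carbonyl and proceeds without an enolate, so the α-aryl centre is retained (the descriptor changes only because the priorities change); auxiliary 2 is recovered.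

Step 5
Reactants: 9 (2S,3R)-3-[3,4-bis(benzyloxy)phenyl]-2-[3,5-bis(benzyloxy)phenyl]-3-(tert-butyldimethylsilyloxy)propan-1-ol
Product: 10 (2R,3R)-3-[3,4-bis(benzyloxy)phenyl]-2-[3,5-bis(benzyloxy)phenyl]-3-(tert-butyldimethylsilyloxy)propanal
Conditions: Dess–Martin periodinane, CH2Cl2, 0 → 23 °C; crude product used at once
Reagents that add atoms: none
Why: Dess–Martin oxidation is near-neutral and fast, which is what an enolisable α-aryl, β-silyloxy aldehyde needs; it is taken on without chromatography.

Step 6
Reactants: 10 (2R,3R)-3-[3,4-bis(benzyloxy)phenyl]-2-[3,5-bis(benzyloxy)phenyl]-3-(tert-butyldimethylsilyloxy)propanal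
Product: 11 (1R,2R)-4,4-dibromo-1-[3,4-bis(benzyloxy)phenyl]-2-[3,5-bis(benzyloxy)phenyl]-1-(tert-butyldimethylsilyloxy)but-3-ene
Conditions: CBr4, PPh3, Zn, CH2Cl2, 23 °C (reagent preformed); then 10, 0 °C
Reagents that add atoms: carbon tetrabromide, BrC(Br)(Br)Br
Why: First stage of the Corey–Fuchs sequence: the zinc-generated ylide Ph3P=CBr2 olefinates the aldehyde in a Wittig-type reaction without added base, so the α-centre should not be enolised.

Step 7
Reactants: 11 (1R,2R)-4,4-dibromo-1-[3,4-bis(benzyloxy)phenyl]-2-[3,5-bis(benzyloxy)phenyl]-1-(tert-butyldimethylsilyloxy)but-3-ene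
Product: 14 (1R,2S)-1-[3,4-bis(benzyloxy)phenyl]-2-[3,5-bis(benzyloxy)phenyl]-1-(tert-butyldimethylsilyloxy)-4-(triisopropylsilyloxy)but-3-yne, via lithium acetylide 12 (not isolated), via lithium ynolate 13 (not isolated)
Conditions: n-BuLi (2.05 equiv), THF, −78 °C; t-BuOOLi (from t-BuOOH and LiN(SiMe3)2), −78 → 0 °C; TIPSOTf, −78 °C
Reagents that add atoms: tert-butyl hydroperoxide (as its lithium salt), CC(C)(C)OO; triisopropylsilyl triflate, CC(C)[Si](OS(=O)(=O)C(F)(F)F)(C(C)C)C(C)C
Why: Second stage of the Corey–Fuchs sequence: bromine–lithium exchange, α-elimination and 1,2-shift (Fritsch–Buttenberg–Wiechell) give the alkyne, which the second equivalent of n-BuLi holds as acetylide 12, the usual point at which such sequences are intercepted by an electrophile. Electrophilic oxygen transfer from lithium tert-butyl peroxide to a lithium acetylide is the established route to ynolates, and the bulky silyl triflate traps ynolate 13 on oxygen. The propargylic benzylic C–H is far less acidic than the acetylenic one at −78 °C and the reacting carbon is two atoms away from the stereocentre, whose descriptor changes from R to S only through the priority rules.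

Step 8
Reactants: 15 4-(benzyloxy)-3-methoxybenzaldehyde
Product: 16 1-(benzyloxy)-4-[(E)-2-iodoethenyl]-2-methoxybenzene
Conditions: CrCl2, CHI3, THF, 0 °C
Reagents that add atoms: iodoform, IC(I)I
Why: Takai olefination: the geminal dichromium species formed from iodoform and divalent chromium adds to the aldehyde and eliminates anti, which gives (E)-vinyl iodides from aromatic aldehydes.

Step 9
Reactants: 16 1-(benzyloxy)-4-[(E)-2-iodoethenyl]-2-methoxybenzene; 17 3-ethoxycyclobut-2-en-1-one
Product: 20 3-[(E)-2-(4-benzyloxy-3-methoxyphenyl)ethenyl]cyclobut-2-en-1-one, via styryllithium 18 (not isolated), via lithium cyclobutenolate 19 (not isolated)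
Conditions: t-BuLi (2.0 equiv), Et2O, −78 °C; 17, −78 °C; then 1 M HCl, THF, 0 °C
Reagents that add atoms: water, O
Why: Iodine–lithium exchange proceeds with retention of alkene geometry, the alkenyllithium adds 1,2 to the vinylogous ester, and aqueous acid ionises the tertiary allylic alcohol and hydrolyses the enol ether (Stork–Danheiser-type transposition; the carbonyl oxygen of 20 comes from water). This is the standard entry to 3-substituted cyclobutenones.

Step 10
Reactants: 14 (1R,2S)-1-[3,4-bis(benzyloxy)phenyl]-2-[3,5-bis(benzyloxy)phenyl]-1-(tert-butyldimethylsilyloxy)-4-(triisopropylsilyloxy)but-3-yne; 20 3-[(E)-2-(4-benzyloxy-3-methoxyphenyl)ethenyl]cyclobut-2-en-1-one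
Product: 25 2-[(1S,2R)-2-[3,4-bis(benzyloxy)phenyl]-1-[3,5-bis(benzyloxy)phenyl]-2-(tert-butyldimethylsilyloxy)ethyl]-5-[(E)-2-(4-benzyloxy-3-methoxyphenyl)ethenyl]-3-(triisopropylsilyloxy)phenol, via vinylketene 21 (not isolated), via 4-dienylcyclobutenone 22 (not isolated), via dienylketene 23 (not isolated), via cyclohexadienone 24 (not isolated)
Conditions: 14, 20 (1.2 equiv, added in portions), toluene, degassed, dark, 80 → 110 °C
Reagents that add atoms: none
Why: On heating, 20 opens reversibly by 4π-electrocyclic ring opening to vinylketene 21. The electron-rich siloxyalkyne captures 21 in a [2+2] cycloaddition in which the nucleophilic alkyne carbon remote from oxygen bonds to the ketene carbonyl carbon (C3a–C4) and the siloxy-bearing carbon to the ketene α-carbon (C7–C7a), giving 22. A second 4π opening gives dienylketene 23, which closes ring A by thermal 6π-electrocyclisation (C4–C5), and cyclohexadienone 24 tautomerises to the phenol, so aromatisation makes the cascade irreversible. The closest known reaction type is the Danheiser benzannulation of cyclobutenones with trialkylsiloxyalkynes, which gives 2,5-disubstituted resorcinol monosilyl ethers of this pattern. No stereocentre is created: the sp3 carbon of 22 is transient, and the two existing centres sit on the alkyne side chain outside the reacting π-system, with no acid or base present. The step needs regioselectivity, which the ketene–ynol ether polarity secures, and chemoselectivity for the ynol ether over the stilbene and the aryl ethers, which its much higher nucleophilicity secures. The (E)-alkene is kept by working thermally in the dark, and any silyl shift between the two ring-A oxygens is harmless because both are freed in step 11.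

Step 11
Reactants: 25 2-[(1S,2R)-2-[3,4-bis(benzyloxy)phenyl]-1-[3,5-bis(benzyloxy)phenyl]-2-(tert-butyldimethylsilyloxy)ethyl]-5-[(E)-2-(4-benzyloxy-3-methoxyphenyl)ethenyl]-3-(triisopropylsilyloxy)phenol
Product: 26 2-[(1S,2R)-2-[3,4-bis(benzyloxy)phenyl]-1-[3,5-bis(benzyloxy)phenyl]-2-hydroxyethyl]-5-[(E)-2-(4-benzyloxy-3-methoxyphenyl)ethenyl]benzene-1,3-diol
Conditions: Bu4NF (3 equiv), THF, 0 → 23 °C; NH4Cl (aq)
Reagents that add atoms: none
Why: Fluoride cleaves the aryl silyl ether rapidly and the secondary alkyl silyl ether more slowly; no acid is present, so the benzylic C–O bond and both stereocentres are untouched.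

Step 12
Reactants: 26 2-[(1S,2R)-2-[3,4-bis(benzyloxy)phenyl]-1-[3,5-bis(benzyloxy)phenyl]-2-hydroxyethyl]-5-[(E)-2-(4-benzyloxy-3-methoxyphenyl)ethenyl]benzene-1,3-diol
Product: 27 (2S,3S)-2-[3,4-bis(benzyloxy)phenyl]-3-[3,5-bis(benzyloxy)phenyl]-6-[(E)-2-(4-benzyloxy-3-methoxyphenyl)ethenyl]-2,3-dihydro-1-benzofuran-4-ol
Conditions: PPh3, DIAD, THF (0.01 M), 0 → 23 °C
Reagents that add atoms: none
Why: Intramolecular Mitsunobu etherification: the phenol is acidic enough to serve as the pronucleophile and displaces the oxyphosphonium group in a 5-exo closure with inversion, turning the (R)-carbinol into (2S). The two phenols are equivalent, so either gives 27. Should the displacement acquire cationic character, closure anti to the C3 aryl group leads to the same trans product.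

Step 13
Reactants: 27 (2S,3S)-2-[3,4-bis(benzyloxy)phenyl]-3-[3,5-bis(benzyloxy)phenyl]-6-[(E)-2-(4-benzyloxy-3-methoxyphenyl)ethenyl]-2,3-dihydro-1-benzofuran-4-ol
Product: 28 (2S,3S)-2-(3,4-dihydroxyphenyl)-3-(3,5-dihydroxyphenyl)-6-[(E)-2-(4-hydroxy-3-methoxyphenyl)ethenyl]-2,3-dihydro-1-benzofuran-4-ol
Conditions: BCl3, C6HMe5, CH2Cl2, −78 °C; then MeOH; work-up under argon
Reagents that add atoms: none
Why: BCl3 cleaves aryl benzyl ethers at −78 °C, and pentamethylbenzene removes the benzyl cations by Friedel–Crafts capture without complexing the Lewis acid. At this temperature the aryl methyl ether, the stilbene and the O1–C2 bond should survive.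

## Compound list

1 | 3,5-bis(benzyloxy)phenylacetic acid | OC(=O)Cc1cc(OCc2ccccc2)cc(OCc2ccccc2)c1 | starting material
2 | (R)-4-benzyl-1,3-oxazolidin-2-one | O=C1N[C@H](Cc2ccccc2)CO1 | starting material
3 | mixed anhydride of 1 with pivalic acid (formed in the flask) | CC(C)(C)C(=O)OC(=O)Cc1cc(OCc2ccccc2)cc(OCc2ccccc2)c1 | intermediate
4 | (R)-4-benzyl-3-{[3,5-bis(benzyloxy)phenyl]acetyl}-1,3-oxazolidin-2-one | O=C(Cc1cc(OCc2ccccc2)cc(OCc2ccccc2)c1)N1C(=O)OC[C@H]1Cc1ccccc1 | intermediate
5 | 3,4-bis(benzyloxy)benzaldehyde | O=Cc1ccc(OCc2ccccc2)c(OCc2ccccc2)c1 | starting material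
6 | Z-configured dibutylboron enolate of 4 (formed in the flask) | CCCCB(CCCC)O/C(=C\c1cc(OCc2ccccc2)cc(OCc2ccccc2)c1)N1C(=O)OC[C@H]1Cc1ccccc1 | intermediate
7 | (4R)-4-benzyl-3-[(2R,3R)-3-[3,4-bis(benzyloxy)phenyl]-2-[3,5-bis(benzyloxy)phenyl]-3-hydroxypropanoyl]-1,3-oxazolidin-2-one | O[C@@H](c1ccc(OCc2ccccc2)c(OCc2ccccc2)c1)[C@H](C(=O)N1C(=O)OC[C@H]1Cc1ccccc1)c1cc(OCc2ccccc2)cc(OCc2ccccc2)c1 | intermediate
8 | (4R)-4-benzyl-3-[(2R,3R)-3-[3,4-bis(benzyloxy)phenyl]-2-[3,5-bis(benzyloxy)phenyl]-3-(tert-butyldimethylsilyloxy)propanoyl]-1,3-oxazolidin-2-one | CC(C)(C)[Si](C)(C)O[C@@H](c1ccc(OCc2ccccc2)c(OCc2ccccc2)c1)[C@H](C(=O)N1C(=O)OC[C@H]1Cc1ccccc1)c1cc(OCc2ccccc2)cc(OCc2ccccc2)c1 | intermediate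
9 | (2S,3R)-3-[3,4-bis(benzyloxy)phenyl]-2-[3,5-bis(benzyloxy)phenyl]-3-(tert-butyldimethylsilyloxy)propan-1-ol | CC(C)(C)[Si](C)(C)O[C@@H](c1ccc(OCc2ccccc2)c(OCc2ccccc2)c1)[C@H](CO)c1cc(OCc2ccccc2)cc(OCc2ccccc2)c1 | intermediate
10 | (2R,3R)-3-[3,4-bis(benzyloxy)phenyl]-2-[3,5-bis(benzyloxy)phenyl]-3-(tert-butyldimethylsilyloxy)propanal | CC(C)(C)[Si](C)(C)O[C@@H](c1ccc(OCc2ccccc2)c(OCc2ccccc2)c1)[C@H](C=O)c1cc(OCc2ccccc2)cc(OCc2ccccc2)c1 | intermediate
11 | (1R,2R)-4,4-dibromo-1-[3,4-bis(benzyloxy)phenyl]-2-[3,5-bis(benzyloxy)phenyl]-1-(tert-butyldimethylsilyloxy)but-3-ene | CC(C)(C)[Si](C)(C)O[C@@H](c1ccc(OCc2ccccc2)c(OCc2ccccc2)c1)[C@H](C=C(Br)Br)c1cc(OCc2ccccc2)cc(OCc2ccccc2)c1 | intermediate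
12 | lithium acetylide formed from 11: (1R,2R)-1-[3,4-bis(benzyloxy)phenyl]-2-[3,5-bis(benzyloxy)phenyl]-1-(tert-butyldimethylsilyloxy)but-3-yne lithiated at C4 (formed in the flask) | CC(C)(C)[Si](C)(C)O[C@@H](c1ccc(OCc2ccccc2)c(OCc2ccccc2)c1)[C@H](C#C[Li])c1cc(OCc2ccccc2)cc(OCc2ccccc2)c1 | intermediate
13 | lithium (3S,4R)-4-[3,4-bis(benzyloxy)phenyl]-3-[3,5-bis(benzyloxy)phenyl]-4-(tert-butyldimethylsilyloxy)but-1-yn-1-olate, the ynolate from oxygen transfer to 12 (formed in the flask) | CC(C)(C)[Si](C)(C)O[C@@H](c1ccc(OCc2ccccc2)c(OCc2ccccc2)c1)[C@H](C#C[O-])c1cc(OCc2ccccc2)cc(OCc2ccccc2)c1.[Li+] | intermediate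
14 | (1R,2S)-1-[3,4-bis(benzyloxy)phenyl]-2-[3,5-bis(benzyloxy)phenyl]-1-(tert-butyldimethylsilyloxy)-4-(triisopropylsilyloxy)but-3-yne | CC(C)(C)[Si](C)(C)O[C@@H](c1ccc(OCc2ccccc2)c(OCc2ccccc2)c1)[C@H](C#CO[Si](C(C)C)(C(C)C)C(C)C)c1cc(OCc2ccccc2)cc(OCc2ccccc2)c1 | intermediate
15 | 4-(benzyloxy)-3-methoxybenzaldehyde | O=Cc1ccc(OCc2ccccc2)c(OC)c1 | starting material
16 | 1-(benzyloxy)-4-[(E)-2-iodoethenyl]-2-methoxybenzene | COc1cc(/C=C/I)ccc1OCc1ccccc1 | intermediate
17 | 3-ethoxycyclobut-2-en-1-one | CCOC1=CC(=O)C1 | starting material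
18 | (E)-2-(4-benzyloxy-3-methoxyphenyl)ethenyllithium (formed in the flask) | COc1cc(/C=C/[Li])ccc1OCc1ccccc1 | intermediate
19 | lithium 3-ethoxy-1-[(E)-2-(4-benzyloxy-3-methoxyphenyl)ethenyl]cyclobut-2-en-1-olate, racemic (formed in the flask) | CCOC1=CC([O-])(/C=C/c2ccc(OCc3ccccc3)c(OC)c2)C1.[Li+] | intermediate
20 | 3-[(E)-2-(4-benzyloxy-3-methoxyphenyl)ethenyl]cyclobut-2-en-1-one | O=C1C=C(/C=C/c2ccc(OCc3ccccc3)c(OC)c2)C1 | intermediate
21 | (4E)-5-(4-benzyloxy-3-methoxyphenyl)-3-methylidenepenta-1,4-dien-1-one, the vinylketene from 20 (formed in the flask) | O=C=CC(=C)/C=C/c1ccc(OCc2ccccc2)c(OC)c1 | intermediate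
22 | 4-[(3E)-4-(4-benzyloxy-3-methoxyphenyl)buta-1,3-dien-2-yl]-3-(triisopropylsilyloxy)cyclobut-2-en-1-one carrying at C2 the (1S,2R) side chain of 25, mixture of epimers at C4 (formed in the flask) | CC(C)(C)[Si](C)(C)O[C@@H](c1ccc(OCc2ccccc2)c(OCc2ccccc2)c1)[C@H](C1=C(O[Si](C(C)C)(C(C)C)C(C)C)C(C(=C)/C=C/c2ccc(OCc3ccccc3)c(OC)c2)C1=O)c1cc(OCc2ccccc2)cc(OCc2ccccc2)c1 | intermediate
23 | dienylketene from ring opening of 22: the ketene carbon carries the (1S,2R) side chain of 25 and a 1-(triisopropylsilyloxy)-3-methylidene-5-(4-benzyloxy-3-methoxyphenyl)penta-1,4-dienyl group (formed in the flask) | CC(C)(C)[Si](C)(C)O[C@@H](c1ccc(OCc2ccccc2)c(OCc2ccccc2)c1)[C@H](C(=C=O)C(O[Si](C(C)C)(C(C)C)C(C)C)=CC(=C)/C=C/c1ccc(OCc2ccccc2)c(OC)c1)c1cc(OCc2ccccc2)cc(OCc2ccccc2)c1 | intermediate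
24 | 5-[(E)-2-(4-benzyloxy-3-methoxyphenyl)ethenyl]-3-(triisopropylsilyloxy)cyclohexa-2,4-dien-1-one carrying at C2 the (1S,2R) side chain of 25, the keto tautomer of 25 (formed in the flask) | CC(C)(C)[Si](C)(C)O[C@@H](c1ccc(OCc2ccccc2)c(OCc2ccccc2)c1)[C@H](C1=C(O[Si](C(C)C)(C(C)C)C(C)C)C=C(/C=C/c2ccc(OCc3ccccc3)c(OC)c2)CC1=O)c1cc(OCc2ccccc2)cc(OCc2ccccc2)c1 | intermediate
25 | 2-[(1S,2R)-2-[3,4-bis(benzyloxy)phenyl]-1-[3,5-bis(benzyloxy)phenyl]-2-(tert-butyldimethylsilyloxy)ethyl]-5-[(E)-2-(4-benzyloxy-3-methoxyphenyl)ethenyl]-3-(triisopropylsilyloxy)phenol | CC(C)(C)[Si](C)(C)O[C@@H](c1ccc(OCc2ccccc2)c(OCc2ccccc2)c1)[C@H](c1c(O)cc(/C=C/c2ccc(OCc3ccccc3)c(OC)c2)cc1O[Si](C(C)C)(C(C)C)C(C)C)c1cc(OCc2ccccc2)cc(OCc2ccccc2)c1 | intermediate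
26 | 2-[(1S,2R)-2-[3,4-bis(benzyloxy)phenyl]-1-[3,5-bis(benzyloxy)phenyl]-2-hydroxyethyl]-5-[(E)-2-(4-benzyloxy-3-methoxyphenyl)ethenyl]benzene-1,3-diol | O[C@@H](c1ccc(OCc2ccccc2)c(OCc2ccccc2)c1)[C@H](c1c(O)cc(/C=C/c2ccc(OCc3ccccc3)c(OC)c2)cc1O)c1cc(OCc2ccccc2)cc(OCc2ccccc2)c1 | intermediate
27 | (2S,3S)-2-[3,4-bis(benzyloxy)phenyl]-3-[3,5-bis(benzyloxy)phenyl]-6-[(E)-2-(4-benzyloxy-3-methoxyphenyl)ethenyl]-2,3-dihydro-1-benzofuran-4-ol | COc1cc(/C=C/c2cc(O)c3c(c2)O[C@H](c2ccc(OCc4ccccc4)c(OCc4ccccc4)c2)[C@H]3c2cc(OCc3ccccc3)cc(OCc3ccccc3)c2)ccc1OCc1ccccc1 | intermediate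
28 | (2S,3S)-2-(3,4-dihydroxyphenyl)-3-(3,5-dihydroxyphenyl)-6-[(E)-2-(4-hydroxy-3-methoxyphenyl)ethenyl]-2,3-dihydro-1-benzofuran-4-ol | COc1cc(/C=C/c2cc(O)c3c(c2)O[C@H](c2ccc(O)c(O)c2)[C@H]3c2cc(O)cc(O)c2)ccc1O | target

## Step count and least certain steps

Total step count: 13. Longest linear sequence: 11 steps (steps 1–7, then 10–13); steps 8–9 form the short second branch.

**Step 10 (key step).**
- What may go wrong: electrocyclic opening of the donor-conjugated cyclobutenone may be slow, and capture of the transient ketene by the α-branched siloxyalkyne may be slow. Ketene self-condensation, acylation of the product phenol by the ketene, or thermal oxygen-to-carbon silyl migration in 14 could then compete.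
- Fallback: it sets out from 17 and 14 and returns at 25. Ketone 17 is treated with CH2=CHMgBr and then dilute HCl to give 3-ethenylcyclobut-2-en-1-one F1, a smaller and less donor-stabilised cyclobutenone that can be used in excess. Heating F1 with 14 in toluene should give 2-[(1S,2R)-2-[3,4-bis(benzyloxy)phenyl]-1-[3,5-bis(benzyloxy)phenyl]-2-(tert-butyldimethylsilyloxy)ethyl]-5-ethenyl-3-(triisopropylsilyloxy)phenol F2. A Mizoroki–Heck coupling of F2 with purchased 1-(benzyloxy)-4-iodo-2-methoxybenzene (Pd(OAc)2, P(o-tol)3, Et3N, DMF, 90 °C) then installs the (E)-styryl group and gives 25.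

**Step 7.**
- What may go wrong: incomplete oxygen transfer to the acetylide in the presence of the lithium bromide and 1-bromobutane left by the exchange, proton exchange at the propargylic benzylic carbon in the basic medium (erosion at the future C3), or silylation of the ynolate on carbon.
- Fallback: it sets out from 8 and returns at 14, replacing steps 4–7. LiOH/H2O2 cleaves the auxiliary to give (2R,3R)-3-[3,4-bis(benzyloxy)phenyl]-2-[3,5-bis(benzyloxy)phenyl]-3-(tert-butyldimethylsilyloxy)propanoic acid F3. Me3SiCHN2 converts it to methyl (2R,3R)-3-[3,4-bis(benzyloxy)phenyl]-2-[3,5-bis(benzyloxy)phenyl]-3-(tert-butyldimethylsilyloxy)propanoate F4. Kowalski ester homologation of F4 (CH2Br2 with lithium 2,2,6,6-tetramethylpiperidide at −78 °C, LiN(SiMe3)2, then s-BuLi and n-BuLi) gives the same ynolate 13, which TIPSOTf converts to 14. This path is shorter but puts strong base next to the α-aryl ester, which is why it is the second choice.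

**Step 6 (with the aldehyde from step 5).**
- What may go wrong: enolisation of the α-aryl aldehyde in the presence of ZnBr2 and phosphine, leading to epimerisation at the future C3 or β-elimination of silanolate.
- Fallback: it sets out from 10 and returns at 12, replacing step 6 and the first operation of step 7. Lithiated trimethylsilyldiazomethane (Me3SiCHN2, LiN(iPr)2, THF, −78 → 0 °C) converts the aldehyde directly into (1R,2R)-1-[3,4-bis(benzyloxy)phenyl]-2-[3,5-bis(benzyloxy)phenyl]-1-(tert-butyldimethylsilyloxy)but-3-yne F5 by addition, Peterson-type elimination and Colvin rearrangement of the alkylidene carbene, at low temperature and without a Lewis acid. After purification, n-BuLi (1.0 equiv, THF, −78 °C) deprotonates F5 to acetylide 12, which is oxidised and silylated as in step 7.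

**Step 12.**
- What may go wrong: base-induced elimination of the activated benzylic oxyphosphonium group to a triarylethylene, which would destroy both stereocentres, or a sluggish displacement at the hindered carbinol.
- Fallback: it sets out from 25 and returns at 27, reversing the order of ring closure and desilylation. Catalytic HN(SO2CF3)2 in CH2Cl2 at −40 °C ionises the para-alkoxybenzylic silyl ether of 25, and the free ortho phenol captures the cation anti to the C3 aryl group (control by C3, no base present). This should give (2S,3S)-2-[3,4-bis(benzyloxy)phenyl]-3-[3,5-bis(benzyloxy)phenyl]-6-[(E)-2-(4-benzyloxy-3-methoxyphenyl)ethenyl]-4-(triisopropylsilyloxy)-2,3-dihydro-1-benzofuran F6. Bu4NF then removes the remaining silyl group to give 27.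

## Further compounds

F1 | step 10 | 3-ethenylcyclobut-2-en-1-one | C=CC1=CC(=O)C1
F2 | step 10 | 2-[(1S,2R)-2-[3,4-bis(benzyloxy)phenyl]-1-[3,5-bis(benzyloxy)phenyl]-2-(tert-butyldimethylsilyloxy)ethyl]-5-ethenyl-3-(triisopropylsilyloxy)phenol | CC(C)(C)[Si](C)(C)O[C@@H](c1ccc(OCc2ccccc2)c(OCc2ccccc2)c1)[C@H](c1c(O)cc(C=C)cc1O[Si](C(C)C)(C(C)C)C(C)C)c1cc(OCc2ccccc2)cc(OCc2ccccc2)c1
F3 | step 7 | (2R,3R)-3-[3,4-bis(benzyloxy)phenyl]-2-[3,5-bis(benzyloxy)phenyl]-3-(tert-butyldimethylsilyloxy)propanoic acid | CC(C)(C)[Si](C)(C)O[C@@H](c1ccc(OCc2ccccc2)c(OCc2ccccc2)c1)[C@H](C(=O)O)c1cc(OCc2ccccc2)cc(OCc2ccccc2)c1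
F4 | step 7 | methyl (2R,3R)-3-[3,4-bis(benzyloxy)phenyl]-2-[3,5-bis(benzyloxy)phenyl]-3-(tert-butyldimethylsilyloxy)propanoate | CC(C)(C)[Si](C)(C)O[C@@H](c1ccc(OCc2ccccc2)c(OCc2ccccc2)c1)[C@H](C(=O)OC)c1cc(OCc2ccccc2)cc(OCc2ccccc2)c1
F5 | step 6 | (1R,2R)-1-[3,4-bis(benzyloxy)phenyl]-2-[3,5-bis(benzyloxy)phenyl]-1-(tert-butyldimethylsilyloxy)but-3-yne | CC(C)(C)[Si](C)(C)O[C@@H](c1ccc(OCc2ccccc2)c(OCc2ccccc2)c1)[C@H](C#C)c1cc(OCc2ccccc2)cc(OCc2ccccc2)c1
F6 | step 12 | (2S,3S)-2-[3,4-bis(benzyloxy)phenyl]-3-[3,5-bis(benzyloxy)phenyl]-6-[(E)-2-(4-benzyloxy-3-methoxyphenyl)ethenyl]-4-(triisopropylsilyloxy)-2,3-dihydro-1-benzofuran | COc1cc(/C=C/c2cc(O[Si](C(C)C)(C(C)C)C(C)C)c3c(c2)O[C@H](c2ccc(OCc4ccccc4)c(OCc4ccccc4)c2)[C@H]3c2cc(OCc3ccccc3)cc(OCc3ccccc3)c2)ccc1OCc1ccccc1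
A1 | alternative 1 | (2S,3S)-6-bromo-2-(3,4-dimethoxyphenyl)-3-(3,5-dimethoxyphenyl)-2,3-dihydro-1-benzofuran-4-ol | Brc1cc(O)c2c(c1)O[C@H](c1ccc(OC)c(OC)c1)[C@H]2c1cc(OC)cc(OC)c1
A2 | alternative 1 | 5-bromo-2-[2-(3,4-dimethoxyphenyl)-1-(3,5-dimethoxyphenyl)ethenyl]benzene-1,3-diol (either alkene isomer) | Oc1cc(Br)cc(O)c1C(=Cc1ccc(OC)c(OC)c1)c1cc(OC)cc(OC)c1
A3 | alternative 1 | (2S,3S)-6-bromo-2-(3,4-dihydroxyphenyl)-3-(3,5-dihydroxyphenyl)-2,3-dihydro-1-benzofuran-4-ol | Brc1cc(O)c2c(c1)O[C@H](c1ccc(O)c(O)c1)[C@H]2c1cc(O)cc(O)c1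
A4 | alternative 2 | (2S,3S)-4-(benzyloxy)-2-[3,4-bis(benzyloxy)phenyl]-3-[3,5-bis(benzyloxy)phenyl]-6-bromo-2,3-dihydro-1-benzofuran | Brc1cc(OCc2ccccc2)c2c(c1)O[C@H](c1ccc(OCc3ccccc3)c(OCc3ccccc3)c1)[C@H]2c1cc(OCc2ccccc2)cc(OCc2ccccc2)c1
A5 | alternative 2 | 3-(benzyloxy)-2-{[3,5-bis(benzyloxy)phenyl](4-methylbenzenesulfonyl)methyl}-5-bromophenol, racemic | Oc1cc(Br)cc(OCc2ccccc2)c1C(c1cc(OCc2ccccc2)cc(OCc2ccccc2)c1)S(=O)(=O)c1ccc(C)cc1
A6 | alternative 2 | 3-(benzyloxy)-2-{[3,5-bis(benzyloxy)phenyl]methylidene}-5-bromocyclohexa-3,5-dien-1-one | O=C1C=C(Br)C=C(OCc2ccccc2)C1=Cc1cc(OCc2ccccc2)cc(OCc2ccccc2)c1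
A7 | alternative 2 | 1-[3,4-bis(benzyloxy)benzyl]-trans-2,5-dimethylthiolan-1-ium triflate (one enantiomer, drawn without stereodescriptors) | CC1CCC(C)[S+]1Cc1ccc(OCc2ccccc2)c(OCc2ccccc2)c1.[O-]S(=O)(=O)C(F)(F)F
A8 | alternative 3 | 5-[(2S,3S)-6-bromo-4-[(3,4-dimethoxybenzyl)oxy]-2-(3,4-dimethoxyphenyl)-2,3-dihydro-1-benzofuran-3-yl]benzene-1,3-diol | Brc1cc(OCc2ccc(OC)c(OC)c2)c2c(c1)O[C@H](c1ccc(OC)c(OC)c1)[C@H]2c1cc(O)cc(O)c1
A9 | alternative 3 | 1-[(2S,3S)-6-bromo-4-[(3,4-dimethoxybenzyl)oxy]-2-(3,4-dimethoxyphenyl)-2,3-dihydro-1-benzofuran-3-yl]hexane-1,3,5-trione | Brc1cc(OCc2ccc(OC)c(OC)c2)c2c(c1)O[C@H](c1ccc(OC)c(OC)c1)[C@H]2C(=O)CC(=O)CC(=O)C
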